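**Assumption:** the target has no stereocentres and no E/Z-stereogenic alkenes (both olefins are gem-dimethyl prenyl groups), so it is achiral and no stereocontrol is needed.

## Retrosynthetic overview

1. Lupalbigenin 16 ⇐ tris-MOM ether 15 by global acetal cleavage.
2. The pyranone ring is the only ring built and is formed last. C4–C3 and O1–C2 come from a Rh(III) aldehyde C–H activation/oxidative [4+2] annulation of salicylaldehyde 7 with aryl(silyl)alkyne 13, where silicon is a traceless regiocontrol group.
3. 7 ⇐ C2-symmetric phenol 6 (ortho-formylation) ⇐ Ir C–H borylation/oxidation of 4 ⇐ resorcinol + prenyl bromide (directed metalation).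
4. 13 ⇐ Sonogashira coupling of bromide 11 with TMS-acetylene; 11 ⇐ 4-bromophenol (ortho-iodination, I/Mg exchange, prenylation).
5. Both benzene rings are purchased. The symmetry of 6 (prenyl para to OH, two equivalent ortho C–H) fixes 6-prenyl rather than 8-prenyl.

## Route

**Step 1**
Reactants: 1 resorcinol
Product: 2 1,3-bis(methoxymethoxy)benzene
Conditions: NaH, MOMCl, DMF, 0 °C → rt
Reagents that add atoms: chloromethyl methyl ether (MOMCl), COCCl
Why: Williamson-type O-alkylation of both phenoxides; MOM serves as protecting group and as the directing group for step 2.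

**Step 2**
Reactants: 2 1,3-bis(methoxymethoxy)benzene; 3 prenyl bromide
Product: 4 1,3-bis(methoxymethoxy)-2-(3-methylbut-2-en-1-yl)benzene
Conditions: n-BuLi, THF, 0 °C → rt; CuI, −40 °C; then 3, −40 °C → rt
Reagents that add atoms: none (prenyl comes from 3)
Why: Directed ortho-metalation occurs at C2 between the two cooperating OMOM groups, and the aryl-copper species is alkylated at the primary (α) carbon of prenyl bromide.

**Step 3**
Reactants: 4 1,3-bis(methoxymethoxy)-2-prenylbenzene
Product: 6 3,5-bis(methoxymethoxy)-4-(3-methylbut-2-en-1-yl)phenol, via pinacol boronate 5 (not isolated)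
Conditions: [Ir(OMe)(cod)]2 (1.5 mol%), dtbpy (3 mol%), B2pin2 (0.75 equiv), THF, 60 °C; evaporate; then 30% H2O2, aq NaOH, THF, 0 °C
Reagents that add atoms: bis(pinacolato)diboron, CC1(C)OB(OC1(C)C)B1OC(C)(C)C(C)(C)O1 (boron is lost again); hydrogen peroxide, OO (supplies the phenolic O)
Why: Sterically controlled Ir-catalysed aromatic C–H borylation hits C5, the only C–H without an ortho substituent, and basic peroxide oxidises C–B to C–OH without epoxidising the electron-rich olefin (one-pot C–H hydroxylation).

**Step 4**
Reactants: 6 3,5-bis(methoxymethoxy)-4-prenylphenol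
Product: 7 6-hydroxy-2,4-bis(methoxymethoxy)-3-(3-methylbut-2-en-1-yl)benzaldehyde
Conditions: MgCl2, Et3N, (CH2O)n, MeCN, reflux
Reagents that add atoms: paraformaldehyde, C=O
Why: Magnesium-phenoxide-mediated ortho-formylation (Casnati–Skattebøl type) is ortho-specific and non-acidic; the two ortho sites are equivalent and para is blocked, so a single isomer forms.

**Step 5**
Reactants: 8 4-bromophenol
Product: 9 4-bromo-2-iodophenol
Conditions: NIS (1.0 equiv), p-TsOH (10 mol%), MeCN, rt
Reagents that add atoms: N-iodosuccinimide, O=C1CCC(=O)N1I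
Why: Electrophilic aromatic iodination goes ortho to OH because para is blocked by Br; this is cleaner than direct phenoxide C-prenylation, which gives O-/C-/bis-alkylation mixtures.

**Step 6**
Reactants: 9 4-bromo-2-iodophenol
Product: 10 4-bromo-2-iodo-1-(methoxymethoxy)benzene
Conditions: MOMCl, i-Pr2NEt, CH2Cl2, 0 °C → rt
Reagents that add atoms: chloromethyl methyl ether, COCCl
Why: Standard phenol O-alkylation to the MOM acetal.

**Step 7**
Reactants: 10 4-bromo-2-iodo-1-(methoxymethoxy)benzene; 3 prenyl bromide
Product: 11 4-bromo-1-(methoxymethoxy)-2-(3-methylbut-2-en-1-yl)benzene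
Conditions: i-PrMgCl·LiCl, THF, −30 °C; CuI (10 mol%); then 3, −30 → 0 °C
Reagents that add atoms: none (prenyl comes from 3)
Why: Chemoselective, OMOM-assisted iodine–magnesium exchange (I much faster than Br) followed by Cu-catalysed allylic substitution at the unhindered α-carbon of prenyl bromide.

**Step 8**
Reactants: 11 4-bromo-1-(methoxymethoxy)-2-prenylbenzene; 12 ethynyltrimethylsilane
Product: 13 {[4-(methoxymethoxy)-3-(3-methylbut-2-en-1-yl)phenyl]ethynyl}trimethylsilane
Conditions: PdCl2(PhCN)2 (3 mol%), P(t-Bu)3·HBF4 (6 mol%), CuI (2 mol%), i-Pr2NH, dioxane, rt → 45 °C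
Reagents that add atoms: none (alkyne comes from 12)
Why: Sonogashira coupling with a bulky electron-rich phosphine activates the electron-rich aryl bromide under mild conditions; the trisubstituted olefin is inert to Heck insertion at this temperature.

**Step 9**
Reactants: 7 6-hydroxy-2,4-bis(methoxymethoxy)-3-prenylbenzaldehyde; 13 aryl(trimethylsilyl)alkyne (1.2 equiv)
Product: 15 5,7-bis(methoxymethoxy)-3-[4-(methoxymethoxy)-3-(3-methylbut-2-en-1-yl)phenyl]-6-(3-methylbut-2-en-1-yl)-4H-chromen-4-one, via 2-trimethylsilyl isoflavone 14 (not isolated)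
Conditions: [Cp*Rh(MeCN)3](SbF6)2 (5 mol%), Cu(OAc)2 (2.2 equiv), NaOAc (1 equiv), DCE, 80 °C, N2; then TBAF/AcOH (1:1, 1.5 equiv), THF, rt
Reagents that add atoms: none (Cu(OAc)2 is the oxidant; SiMe3 is lost)
Why: Proposed new method: silyl-directed Rh(III) oxidative annulation of a salicylaldehyde to an isoflavone — phenoxide-directed, acetate-assisted rhodation of the formyl C–H gives a five-membered acyl-rhodacycle; the alkyne inserts with Rh on the silicon-bearing carbon (α-silyl stabilisation of the C–Rh bond, and the bulky SiMe3 stays away from the forming C–C bond), so the acyl carbon bonds to the aryl-bearing carbon (C4–C3); C–O reductive elimination closes O1–C2, Cu(II) reoxidises Rh(I), and buffered fluoride removes the C2 silyl group to give the 2-unsubstituted 3-aryl chromone; the closest known reactions are the Rh-catalysed oxidative annulation of salicylaldehydes with symmetrical internal alkynes to 2,3-disubstituted chromones and the silyl-controlled regiochemistry of Larock-type heteroannulations.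

**Step 10**
Reactants: 15 tris-MOM lupalbigenin
Product: 16 lupalbigenin, 5,7-dihydroxy-3-[4-hydroxy-3-(3-methylbut-2-en-1-yl)phenyl]-6-(3-methylbut-2-en-1-yl)-4H-chromen-4-one
Conditions: 3 M aq HCl/MeOH (1:4), 50 °C, monitored and stopped at full conversion
Reagents that add atoms: none
Why: Acid-catalysed acetal hydrolysis removes all three MOM groups; mild methanolic HCl is the usual way to unmask prenylated isoflavones without cyclising the prenyl groups onto the neighbouring phenols.

## Compound list

1 | resorcinol | Oc1cccc(O)c1 | starting material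
2 | 1,3-bis(methoxymethoxy)benzene | COCOc1cccc(OCOC)c1 | intermediate
3 | prenyl bromide (1-bromo-3-methylbut-2-ene) | CC(C)=CCBr | starting material
4 | 1,3-bis(methoxymethoxy)-2-(3-methylbut-2-en-1-yl)benzene | COCOc1cccc(OCOC)c1CC=C(C)C | intermediate
5 | 2-[3,5-bis(methoxymethoxy)-4-(3-methylbut-2-en-1-yl)phenyl]-4,4,5,5-tetramethyl-1,3,2-dioxaborolane | COCOc1cc(B2OC(C)(C)C(C)(C)O2)cc(OCOC)c1CC=C(C)C | intermediate (not isolated, step 3)
6 | 3,5-bis(methoxymethoxy)-4-(3-methylbut-2-en-1-yl)phenol | COCOc1cc(O)cc(OCOC)c1CC=C(C)C | intermediate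
7 | 6-hydroxy-2,4-bis(methoxymethoxy)-3-(3-methylbut-2-en-1-yl)benzaldehyde | O=Cc1c(O)cc(OCOC)c(CC=C(C)C)c1OCOC | intermediate
8 | 4-bromophenol | Oc1ccc(Br)cc1 | starting material
9 | 4-bromo-2-iodophenol | Oc1ccc(Br)cc1I | intermediate
10 | 4-bromo-2-iodo-1-(methoxymethoxy)benzene | COCOc1ccc(Br)cc1I | intermediate
11 | 4-bromo-1-(methoxymethoxy)-2-(3-methylbut-2-en-1-yl)benzene | COCOc1ccc(Br)cc1CC=C(C)C | intermediate
12 | ethynyltrimethylsilane | C#C[Si](C)(C)C | starting material
13 | {[4-(methoxymethoxy)-3-(3-methylbut-2-en-1-yl)phenyl]ethynyl}trimethylsilane | COCOc1ccc(C#C[Si](C)(C)C)cc1CC=C(C)C | intermediate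
14 | 5,7-bis(methoxymethoxy)-3-[4-(methoxymethoxy)-3-(3-methylbut-2-en-1-yl)phenyl]-6-(3-methylbut-2-en-1-yl)-2-(trimethylsilyl)-4H-chromen-4-one | COCOc1ccc(cc1CC=C(C)C)-c1c([Si](C)(C)C)oc2cc(OCOC)c(CC=C(C)C)c(OCOC)c2c1=O | intermediate (not isolated, step 9)
15 | 5,7-bis(methoxymethoxy)-3-[4-(methoxymethoxy)-3-(3-methylbut-2-en-1-yl)phenyl]-6-(3-methylbut-2-en-1-yl)-4H-chromen-4-one | COCOc1ccc(cc1CC=C(C)C)-c1coc2cc(OCOC)c(CC=C(C)C)c(OCOC)c2c1=O | intermediate
16 | lupalbigenin | CC(C)=CCc1cc(-c2coc3cc(O)c(CC=C(C)C)c(O)c3c2=O)ccc1O | target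

## Step count

Total steps: 10 (steps 3 and 9 are one-pot, two-stage operations).
Longest linear sequence: 6 (1→2→4→6→7→15→16 via steps 1, 2, 3, 4, 9, 10; the branch through steps 5, 6, 7, 8, 9, 10 is also 6).

## Three steps most likely to fail

1. **Step 9 (proposed new Rh annulation).** Risks: reversed insertion regiochemistry (giving the 2-aryl flavone isomer), sluggish insertion of the hindered silyl alkyne, and Cu-promoted desilylation/homocoupling of 13. Fallback with known chemistry: the 3-iodochromone/Suzuki–Miyaura endgame. Convert 7 to the o-hydroxyacetophenone (MeMgBr, then MnO2), form the enaminone with DMF-DMA, cyclise with I2 to 3-iodo-5,7-bis(methoxymethoxy)-6-prenylchromone, and couple it under Pd catalysis with the pinacol boronate made from bromide 11 (Miyaura borylation) to reach 15.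

2. **Step 3 (Ir C–H borylation with the prenyl olefin present).** Risks: olefin hydroboration or isomerisation by HBpin/Ir–H and catalyst inhibition. Fallback: reverse the order. Borylate/oxidise olefin-free 2 to 3,5-bis(methoxymethoxy)phenol, mask it as the TIPS ether, lithiate between the two OMOM groups (n-BuLi, then CuI and prenyl bromide), and remove TIPS with TBAF to reach the same phenol 6.

3. **Step 10 (acidic removal of three MOM groups).** Risk: acid-catalysed cyclisation of either prenyl group onto its ortho phenol (dimethylchroman formation), especially at C6 between two hydroxyls. Fallback: change the protecting-group strategy to SEM ethers throughout (same directing ability in steps 2 and 7, same stability elsewhere) and unmask at the end with fluoride (TBAF/DMPU), which cannot protonate the olefins and would also remove the C2 silyl group in the same operation.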